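**Retrosynthetic overview**

1. Target 23 ⇐ desilylation and O‑5 acylation of lactone 21 ⇐ Pd/CO lactonisation of bromo‑triol 20 (C12 arrives last as CO; O6–C12 and C11–C12 bonds).
2. The enabling feature is the α‑ketol C8(OH)–C9(=O) of the ten‑membered ring next to C7, which carries the exocyclic C11=C13 unit. This γ,δ‑unsaturated α‑oxy ketone is the product pattern of an oxy‑Claisen shift of an α‑(allyloxy) aldehyde enolate.
3. Tying O(C9) to C13 therefore gives the 12‑membered oxacycle 16 (ring atoms C9, O, C13, C11, C7, C6, C5, C4, C3, C2, C1, C10), which contracts by two atoms to the C1–C10 carbocycle (C7–C8 made, O–C13 broken).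
4. 16 ⇐ RCM (C1=C2) and hydrogenation of ether 12 ⇐ Williamson union of west alcohol 2 (asymmetric crotylboration, sets C10) with east allylic bromide 11 (D‑tartrate acetonide for C5/C6, chelation‑controlled MeMgBr addition for C4, Z‑selective bromo‑Wittig for the C7=C11 geometry).
5. Ring order: dioxolane (chiral pool, temporary) → 12‑membered oxacycle (RCM) → 10‑membered carbocycle (ring contraction) → γ‑lactone (carbonylation).

Key step: step 15

Remark on numbering: germacrane‑type locants of the target are used for every intermediate: ring C1–C3 = the three CH2, C4 = C(CH3)OH, C5 = CH–O‑isovalerate, C6 = lactone CH–O, C7, C8 = CHOH, C9 = C=O, C10 = CH–CH3; C11/C12/C13 = lactone carbons (C13 = exocyclic CH2); CIP letters refer to each compound as drawn.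

Assumption: aldehyde 1 and the isolable ylide ethyl bromo(triphenylphosphoranylidene)acetate are taken as purchased; each is otherwise one routine step from bulk chemicals.

**Step 1**
Reactants: 1 2-[(4-methoxybenzyl)oxy]acetaldehyde
Product: 2 (2S,3S)-1-[(4-methoxybenzyl)oxy]-3-methylpent-4-en-2-ol
Conditions: trans-2-butene, n-BuLi, KOt-Bu, THF, −78 → −45 °C; (−)-Ipc2BOMe [from (+)-α-pinene], −78 °C; BF3·OEt2; 1, −78 °C; NaOH, H2O2
Reagents that add atoms: trans-2-butene (C/C=C/C)
Why: Brown asymmetric crotylboration through a closed chair (Zimmerman–Traxler) transition state: the E‑crotyl geometry should give the anti C9/C10 relationship and the Ipc groups the absolute configuration at C10 (S), the only centre of 2 that survives (C9 is erased in step 15).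

**Step 2**
Reactants: 3 dimethyl (4S,5S)-2,2-dimethyl-1,3-dioxolane-4,5-dicarboxylate
Product: 4 (4S,5S)-N4,N5-dimethoxy-N4,N5,2,2-tetramethyl-1,3-dioxolane-4,5-dicarboxamide
Conditions: MeNH(OMe)·HCl, i-PrMgCl, THF, −20 → 0 °C
Reagents that add atoms: N,O-dimethylhydroxylamine hydrochloride (CNOC.Cl)
Why: Weinreb amide formation by aminolysis of both esters with the chloromagnesium amide; the trans‑dioxolane centres (future C5, C6) are not enolised under these conditions.

**Step 3**
Reactants: 4 (4S,5S)-N4,N5-dimethoxy-N4,N5,2,2-tetramethyl-1,3-dioxolane-4,5-dicarboxamide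
Product: 5 (4S,5S)-5-(but-3-enoyl)-N-methoxy-N,2,2-trimethyl-1,3-dioxolane-4-carboxamide
Conditions: allylMgBr (1.05 equiv), THF, −78 °C; cold aq. NH4Cl
Reagents that add atoms: allylmagnesium bromide (C=CC[Mg]Br)
Why: Weinreb ketone synthesis; the stable magnesium chelate of the first adduct and one equivalent of Grignard reagent should limit the C2‑symmetric bis‑amide to mono‑addition, and the cold quench keeps the β,γ‑double bond out of conjugation.

**Step 4**
Reactants: 5 (4S,5S)-5-(but-3-enoyl)-N-methoxy-N,2,2-trimethyl-1,3-dioxolane-4-carboxamide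
Product: 6 (4S,5S)-5-[(2R)-2-hydroxypent-4-en-2-yl]-N-methoxy-N,2,2-trimethyl-1,3-dioxolane-4-carboxamide
Conditions: MeMgBr (1.2 equiv), THF, −78 °C
Reagents that add atoms: methylmagnesium bromide (C[Mg]Br)
Why: Chelation‑controlled (Cram‑chelate) Grignard addition: Mg bridges the ketone oxygen and the α‑oxygen O‑5 of the dioxolane and methyl enters on the face away from C6, which should set C4 (R); the ketone reacts far faster than the Weinreb amide at −78 °C.

**Step 5**
Reactants: 6 (4S,5S)-5-[(2R)-2-hydroxypent-4-en-2-yl]-N-methoxy-N,2,2-trimethyl-1,3-dioxolane-4-carboxamide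
Product: 7 (4S,5S)-N-methoxy-N,2,2-trimethyl-5-[(2R)-2-(triethylsilyloxy)pent-4-en-2-yl]-1,3-dioxolane-4-carboxamide
Conditions: TESOTf, 2,6-lutidine, CH2Cl2, 0 °C → rt
Reagents that add atoms: triethylsilyl trifluoromethanesulfonate (CC[Si](CC)(CC)OS(=O)(=O)C(F)(F)F)
Why: Silylation of the hindered tertiary alcohol with a silyl triflate; TES is chosen because it leaves together with the acetonide in step 16 and keeps O‑4 out of the base and silylation chemistry of step 15.

**Step 6**
Reactants: 7 (4S,5S)-N-methoxy-N,2,2-trimethyl-5-[(2R)-2-(triethylsilyloxy)pent-4-en-2-yl]-1,3-dioxolane-4-carboxamide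
Product: 8 (4S,5S)-2,2-dimethyl-5-[(2R)-2-(triethylsilyloxy)pent-4-en-2-yl]-1,3-dioxolane-4-carbaldehyde
Conditions: DIBAL-H, THF, −78 °C; Rochelle salt
Reagents that add atoms: none
Why: Weinreb amide reduction stops at the aldehyde (C7) through the stable tetrahedral chelate.

**Step 7**
Reactants: 8 (4S,5S)-2,2-dimethyl-5-[(2R)-2-(triethylsilyloxy)pent-4-en-2-yl]-1,3-dioxolane-4-carbaldehyde
Product: 9 ethyl (2Z)-2-bromo-3-{(4R,5S)-2,2-dimethyl-5-[(2R)-2-(triethylsilyloxy)pent-4-en-2-yl]-1,3-dioxolan-4-yl}prop-2-enoate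
Conditions: Ph3P=C(Br)CO2Et, CH2Cl2, 0 °C → rt
Reagents that add atoms: ethyl bromo(triphenylphosphoranylidene)acetate (CCOC(=O)C(Br)=P(c1ccccc1)(c1ccccc1)c1ccccc1)
Why: Wittig olefination with a stabilised α‑bromo ylide should place the ester trans to C6, i.e. give the (Z)‑α‑bromoenoate with Br cis to C6; the ester carbon becomes C13, so C6 ends trans to C13 as the key step requires.

**Step 8**
Reactants: 9 ethyl (2Z)-2-bromo-3-{(4R,5S)-2,2-dimethyl-5-[(2R)-2-(triethylsilyloxy)pent-4-en-2-yl]-1,3-dioxolan-4-yl}prop-2-enoate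
Product: 10 (2Z)-2-bromo-3-{(4R,5S)-2,2-dimethyl-5-[(2R)-2-(triethylsilyloxy)pent-4-en-2-yl]-1,3-dioxolan-4-yl}prop-2-en-1-ol
Conditions: DIBAL-H (2.2 equiv), CH2Cl2, −78 °C; Rochelle salt
Reagents that add atoms: none
Why: 1,2‑Reduction of the enoate to the allylic alcohol (C13–OH) by an aluminium hydride; the vinyl bromide and the alkene geometry are not affected.

**Step 9**
Reactants: 10 (2Z)-2-bromo-3-{(4R,5S)-2,2-dimethyl-5-[(2R)-2-(triethylsilyloxy)pent-4-en-2-yl]-1,3-dioxolan-4-yl}prop-2-en-1-ol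
Product: 11 (4R,5S)-4-[(1Z)-2,3-dibromoprop-1-en-1-yl]-2,2-dimethyl-5-[(2R)-2-(triethylsilyloxy)pent-4-en-2-yl]-1,3-dioxolane
Conditions: CBr4, PPh3, 2,6-lutidine, CH2Cl2, 0 °C
Reagents that add atoms: carbon tetrabromide (BrC(Br)(Br)Br)
Why: Appel bromination of the primary allylic alcohol; the 2‑bromo substituent disfavours allylic transposition and the buffer protects acetal and silyl ether.

**Step 10**
Reactants: 2 (2S,3S)-1-[(4-methoxybenzyl)oxy]-3-methylpent-4-en-2-ol; 11 (4R,5S)-4-[(1Z)-2,3-dibromoprop-1-en-1-yl]-2,2-dimethyl-5-[(2R)-2-(triethylsilyloxy)pent-4-en-2-yl]-1,3-dioxolane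
Product: 12 1-({[(2S,3S)-2-({(2Z)-2-bromo-3-[(4R,5S)-2,2-dimethyl-5-[(2R)-2-(triethylsilyloxy)pent-4-en-2-yl]-1,3-dioxolan-4-yl]prop-2-en-1-yl}oxy)-3-methylpent-4-en-1-yl]oxy}methyl)-4-methoxybenzene
Conditions: 2, NaH, THF/DMF, 0 °C; then 11, Bu4NI (cat.), 0 °C → rt
Reagents that add atoms: none
Why: Williamson ether synthesis: SN2 attack of the secondary alkoxide (O‑9) on the primary allylic bromide C13 joins the two fragments with the bromoalkene geometry intact.

**Step 11**
Reactants: 12 acyclic ether of step 10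
Product: 13 twelve-membered oxacyclic diene (ring O–C13–C11(Br)=C7–C6–C5–C4–C3–C2=C1–C10–C9; 4R,5S,6R,9S,10S,7Z; C1=C2 as E/Z mixture; 5,6-acetonide, 4-OTES, 9-CH2OPMB)
Conditions: Grubbs II (10 mol%), CH2Cl2 (1 mM), 40 °C
Reagents that add atoms: none
Why: Ring‑closing metathesis of the two monosubstituted alkenes at high dilution closes the 12‑membered ring; the trisubstituted bromoalkene is sterically and electronically inert to the Ru alkylidene, so no small‑ring closure onto C7 or C11 is expected.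

**Step 12**
Reactants: 13 twelve-membered oxacyclic diene
Product: 14 twelve-membered oxacycle, C1–C2 saturated (4R,5S,6R,9S,10S,7Z; 5,6-acetonide, 4-OTES, 9-CH2OPMB)
Conditions: H2 (1 atm), RhCl(PPh3)3 (10 mol%), benzene/EtOH, rt
Reagents that add atoms: none
Why: Homogeneous hydrogenation with Wilkinson's catalyst should reduce only the disubstituted ring alkene; the trisubstituted vinyl bromide and the PMB ether are not touched.

**Step 13**
Reactants: 14 twelve-membered oxacycle, C1–C2 saturated
Product: 15 primary alcohol (9-CH2OH) of the twelve-membered oxacycle (4R,5S,6R,9S,10S,7Z)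
Conditions: DDQ, CH2Cl2/pH 7 buffer, 0 °C
Reagents that add atoms: none
Why: Oxidative cleavage of the PMB ether; the electron‑poor 2‑bromoallyl ether, acetonide and TES ether are stable to buffered DDQ.

**Step 14**
Reactants: 15 primary alcohol of the twelve-membered oxacycle
Product: 16 twelve-membered oxacyclic α-(allyloxy) aldehyde (9-CHO = C8; 4R,5S,6R,9S,10S,7Z)
Conditions: Dess–Martin periodinane, pyridine, CH2Cl2, 0 °C → rt
Reagents that add atoms: none
Why: Dess–Martin oxidation to the aldehyde under buffered, non‑epimerising conditions; the configuration at C9 is in any case erased in the next step.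

**Step 15**
Reactants: 16 twelve-membered oxacyclic α-(allyloxy) aldehyde
Product: 19 ten-membered ketone (4R,5S,6R,7R,8S,10S)-7-(1-bromovinyl)-8-(tert-butyldimethylsilyloxy)-5,6-(isopropylidenedioxy)-4,10-dimethyl-4-(triethylsilyloxy)cyclodecan-9-one (target numbering), via potassium enolate 17 (not isolated), via potassium alkoxide 18 (not isolated)
Conditions: KH (1.1 equiv), THF, 0 °C → rt; then TBSOTf, −78 → 0 °C
Reagents that add atoms: tert-butyldimethylsilyl trifluoromethanesulfonate (CC(C)(C)[Si](C)(C)OS(=O)(=O)C(F)(F)F)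
Why: Proposed new method: KH removes H‑9, the only α‑hydrogen of the α‑(allyloxy) aldehyde, and the resulting (Z)‑enolate 17 (O‑8 cis to the ring oxygen, held by K+ chelation and by the bulk of C10) is a 1‑oxido allyl vinyl ether that undergoes a charge‑accelerated [3,3] shift in which C8–C7 forms and O–C13 breaks, so that O, C13 and C11 leave the ring, C8 enters it and the twelve‑membered oxacycle contracts to the ten‑membered α‑oxido ketone 18, trapped in the flask as its TBS ether; the closest known reaction is the anionic oxy‑Claisen rearrangement of potassium enolates of acyclic α‑allyloxy ketones, with the Claisen ring contraction of macrolactone ketene acetals as the nearest ring‑contracting analogy. The ten‑membered ring is closed by this transannular C8–C7 bond formation through a six‑membered chair transition state; the boat is disfavoured because it eclipses the C10 branch on C9 with the bromine on C11. C7 is set by the C6 stereocentre: A(1,3) strain with the cis bromine holds H‑6 in the alkene plane, and C8 adds anti to the C6–O bond on the face that carries C5 and the tether, which gives the 6,7‑relationship of the trans‑lactone. C8 is set by the two double‑bond geometries: C6 trans to C13 (from the Z‑bromoalkene of step 7) sits equatorial and O‑8 cis to the ether oxygen sits axial in the chair, which gives the anti 7,8‑relationship of the target. The step needs [3,3] over [2,3]‑Wittig selectivity (attack of C9 on C7 would give a nine‑membered ring) and no epimerisation at C10; the potassium counter‑ion, the open CH‑8 terminus against the fully substituted C9, the low temperature and the immediate silylation are relied on for both.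

**Step 16**
Reactants: 19 ten-membered ketone with 5,6-acetonide, 4-OTES and 8-OTBS
Product: 20 (4R,5S,6R,7R,8S,10S)-7-(1-bromovinyl)-8-(tert-butyldimethylsilyloxy)-4,5,6-trihydroxy-4,10-dimethylcyclodecan-9-one (target numbering)
Conditions: AcOH/THF/H2O (3:1:1), 45 °C
Reagents that add atoms: none
Why: Acid hydrolysis of the strained trans‑fused dioxolane and of the tertiary TES ether; the secondary TBS ether should survive and keeps O‑8 masked so that it cannot compete with O‑6 in the lactonisation.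

**Step 17**
Reactants: 20 bromo-triol
Product: 21 (4R,5S,6R,7R,8S,10S)-8-(tert-butyldimethylsilyloxy)-4,5-dihydroxy-9-oxo-germacr-11(13)-en-12,6-olide (8-O-TBS, 5-desacyl target)
Conditions: Pd(PPh3)4 (10 mol%), CO (1 atm), Et3N, MeCN, 60 °C
Reagents that add atoms: carbon monoxide ([C-]#[O+])
Why: Pd‑catalysed carbonylative lactonisation of a 2‑bromoallyl carbinol: oxidative addition, CO insertion and capture of the acyl‑palladium by O‑6 in a five‑membered ring (preferred over the six‑membered closure through O‑5) should give the α‑methylene‑γ‑butyrolactone directly.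

**Step 18**
Reactants: 21 lactone diol
Product: 22 8-O-TBS ether of the target (5-O-isovalerate)
Conditions: (i-BuCO)2O, DMAP, Et3N, CH2Cl2, 0 °C → rt
Reagents that add atoms: 3-methylbutanoic anhydride (CC(C)CC(=O)OC(=O)CC(C)C)
Why: DMAP‑catalysed acylation is selective for the secondary C5–OH over the tertiary C4–OH.

**Step 19**
Reactants: 22 8-O-TBS ether of the target
Product: 23 CNP0240128.1 (4R,5S,6R,7S,8S,10S)
Conditions: HF·pyridine, pyridine, THF, 0 °C → rt
Reagents that add atoms: none
Why: Fluoride‑mediated desilylation under mildly acidic conditions spares the α‑methylene lactone, the ester and the epimerisable α‑ketol.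

**Compound list**

1 | 2-[(4-methoxybenzyl)oxy]acetaldehyde | COc1ccc(COCC=O)cc1 | starting material
2 | (2S,3S)-1-[(4-methoxybenzyl)oxy]-3-methylpent-4-en-2-ol | COc1ccc(COC[C@@H](O)[C@@H](C)C=C)cc1 | intermediate
3 | dimethyl (4S,5S)-2,2-dimethyl-1,3-dioxolane-4,5-dicarboxylate (D-tartrate acetonide) | COC(=O)[C@H]1OC(C)(C)O[C@@H]1C(=O)OC | starting material
4 | (4S,5S)-N4,N5-dimethoxy-N4,N5,2,2-tetramethyl-1,3-dioxolane-4,5-dicarboxamide | CON(C)C(=O)[C@H]1OC(C)(C)O[C@@H]1C(=O)N(C)OC | intermediate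
5 | (4S,5S)-5-(but-3-enoyl)-N-methoxy-N,2,2-trimethyl-1,3-dioxolane-4-carboxamide | C=CCC(=O)[C@H]1OC(C)(C)O[C@@H]1C(=O)N(C)OC | intermediate
6 | (4S,5S)-5-[(2R)-2-hydroxypent-4-en-2-yl]-N-methoxy-N,2,2-trimethyl-1,3-dioxolane-4-carboxamide | C=CC[C@@](C)(O)[C@H]1OC(C)(C)O[C@@H]1C(=O)N(C)OC | intermediate
7 | (4S,5S)-N-methoxy-N,2,2-trimethyl-5-[(2R)-2-(triethylsilyloxy)pent-4-en-2-yl]-1,3-dioxolane-4-carboxamide | C=CC[C@@](C)(O[Si](CC)(CC)CC)[C@H]1OC(C)(C)O[C@@H]1C(=O)N(C)OC | intermediate
8 | (4S,5S)-2,2-dimethyl-5-[(2R)-2-(triethylsilyloxy)pent-4-en-2-yl]-1,3-dioxolane-4-carbaldehyde | C=CC[C@@](C)(O[Si](CC)(CC)CC)[C@H]1OC(C)(C)O[C@@H]1C=O | intermediate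
9 | ethyl (2Z)-2-bromo-3-{(4R,5S)-2,2-dimethyl-5-[(2R)-2-(triethylsilyloxy)pent-4-en-2-yl]-1,3-dioxolan-4-yl}prop-2-enoate | C=CC[C@@](C)(O[Si](CC)(CC)CC)[C@H]1OC(C)(C)O[C@@H]1/C=C(\Br)C(=O)OCC | intermediate
10 | (2Z)-2-bromo-3-{(4R,5S)-2,2-dimethyl-5-[(2R)-2-(triethylsilyloxy)pent-4-en-2-yl]-1,3-dioxolan-4-yl}prop-2-en-1-ol | C=CC[C@@](C)(O[Si](CC)(CC)CC)[C@H]1OC(C)(C)O[C@@H]1/C=C(\Br)CO | intermediate
11 | (4R,5S)-4-[(1Z)-2,3-dibromoprop-1-en-1-yl]-2,2-dimethyl-5-[(2R)-2-(triethylsilyloxy)pent-4-en-2-yl]-1,3-dioxolane | C=CC[C@@](C)(O[Si](CC)(CC)CC)[C@H]1OC(C)(C)O[C@@H]1/C=C(\Br)CBr | intermediate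
12 | 1-({[(2S,3S)-2-({(2Z)-2-bromo-3-[(4R,5S)-2,2-dimethyl-5-[(2R)-2-(triethylsilyloxy)pent-4-en-2-yl]-1,3-dioxolan-4-yl]prop-2-en-1-yl}oxy)-3-methylpent-4-en-1-yl]oxy}methyl)-4-methoxybenzene | C=CC[C@@](C)(O[Si](CC)(CC)CC)[C@H]1OC(C)(C)O[C@@H]1/C=C(\Br)CO[C@H](COCc1ccc(OC)cc1)[C@@H](C)C=C | intermediate
13 | twelve-membered oxacyclic diene (ring O–C13–C11(Br)=C7–C6–C5–C4–C3–C2=C1–C10–C9; 4R,5S,6R,9S,10S,7Z; C1=C2 E/Z mixture; 5,6-acetonide, 4-OTES, 9-CH2OPMB) | C=2C[C@@](C)(O[Si](CC)(CC)CC)[C@H]1OC(C)(C)O[C@@H]1/C=C(\Br)CO[C@H](COCc1ccc(OC)cc1)[C@@H](C)C2 | intermediate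
14 | twelve-membered oxacycle, C1–C2 saturated (4R,5S,6R,9S,10S,7Z; 5,6-acetonide, 4-OTES, 9-CH2OPMB) | C2C[C@@](C)(O[Si](CC)(CC)CC)[C@H]1OC(C)(C)O[C@@H]1/C=C(\Br)CO[C@H](COCc1ccc(OC)cc1)[C@@H](C)C2 | intermediate
15 | primary alcohol (9-CH2OH) of the twelve-membered oxacycle (4R,5S,6R,9S,10S,7Z) | C2C[C@@](C)(O[Si](CC)(CC)CC)[C@H]1OC(C)(C)O[C@@H]1/C=C(\Br)CO[C@H](CO)[C@@H](C)C2 | intermediate
16 | twelve-membered oxacyclic α-(allyloxy) aldehyde (9-CHO = C8; 4R,5S,6R,9S,10S,7Z) | C2C[C@@](C)(O[Si](CC)(CC)CC)[C@H]1OC(C)(C)O[C@@H]1/C=C(\Br)CO[C@H](C=O)[C@@H](C)C2 | intermediate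
17 | potassium (Z)-enolate of 16 (O-8 cis to the ring oxygen; 4R,5S,6R,10S,7Z) | C2C[C@@](C)(O[Si](CC)(CC)CC)[C@H]1OC(C)(C)O[C@@H]1/C=C(\Br)CO/C(=C\[O-])[C@@H](C)C2.[K+] | intermediate
18 | potassium alkoxide of the ring-contracted α-ketol (ten-membered ring; 4R,5S,6R,7S,8S,10S) | C=C(Br)[C@H]1[C@H]([O-])C(=O)[C@@H](C)CCC[C@@](C)(O[Si](CC)(CC)CC)[C@H]2OC(C)(C)O[C@H]12.[K+] | intermediate
19 | (4R,5S,6R,7R,8S,10S)-7-(1-bromovinyl)-8-(tert-butyldimethylsilyloxy)-5,6-(isopropylidenedioxy)-4,10-dimethyl-4-(triethylsilyloxy)cyclodecan-9-one (target numbering) | C=C(Br)[C@H]1[C@H](O[Si](C)(C)C(C)(C)C)C(=O)[C@@H](C)CCC[C@@](C)(O[Si](CC)(CC)CC)[C@H]2OC(C)(C)O[C@H]12 | intermediate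
20 | (4R,5S,6R,7R,8S,10S)-7-(1-bromovinyl)-8-(tert-butyldimethylsilyloxy)-4,5,6-trihydroxy-4,10-dimethylcyclodecan-9-one (target numbering) | C=C(Br)[C@H]1[C@H](O[Si](C)(C)C(C)(C)C)C(=O)[C@@H](C)CCC[C@@](C)(O)[C@@H](O)[C@@H]1O | intermediate
21 | (4R,5S,6R,7R,8S,10S)-8-(tert-butyldimethylsilyloxy)-4,5-dihydroxy-9-oxo-germacr-11(13)-en-12,6-olide | C=C1C(=O)O[C@@H]2[C@@H]1[C@H](O[Si](C)(C)C(C)(C)C)C(=O)[C@@H](C)CCC[C@@](C)(O)[C@H]2O | intermediate
22 | 8-O-TBS ether of the target (5-O-isovalerate; 4R,5S,6R,7R,8S,10S) | C=C1C(=O)O[C@@H]2[C@@H]1[C@H](O[Si](C)(C)C(C)(C)C)C(=O)[C@@H](C)CCC[C@@](C)(O)[C@H]2OC(=O)CC(C)C | intermediate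
23 | CNP0240128.1 (4R,5S,6R,7S,8S,10S) | C=C1C(=O)O[C@@H]2[C@@H]1[C@H](O)C(=O)[C@@H](C)CCC[C@@](C)(O)[C@H]2OC(=O)CC(C)C | target

**Step count and risks**

Total step count: 19. Longest linear sequence: 18 steps (steps 2–19, from 3).

Steps most likely to fail:

1. Step 15 (Proposed new method). What may go wrong: a competing [2,3]-Wittig shift of the enolate, aldol oligomerisation of the aldehyde enolate, base-mediated epimerisation at C10 before silylation, or erosion of the C8 configuration through loss of enolate geometry. The fallback is the neutral, thermal Claisen manifold, which sets out from 16. Soft enolisation–silylation (TBSOTf, Et3N, CH2Cl2, −78 °C) should give the isolable (Z)-tert-butyldimethylsilyl enol ether F1, the isomer with the two oxygens cis being expected on steric grounds. Heating F1 (toluene, 110 °C, trace Et3N) is a Claisen rearrangement of a silyl enol ether of an α-allyloxy carbonyl compound and carries the silyl group onto O-8, so it comes back to the route at 19 with no charged intermediate.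

2. Step 4. What may go wrong: enolisation of the β,γ-unsaturated ketone by the Grignard reagent (with migration of the double bond into conjugation), or incomplete chelate control leading to poor facial selectivity at C4. The fallback reverses the order of the two C–C bond formations and sets out from 4. Mono-addition of MeMgBr (THF, −78 °C) gives the methyl ketone (4S,5S)-5-acetyl-N-methoxy-N,2,2-trimethyl-1,3-dioxolane-4-carboxamide F2. Non-chelating allylation (potassium allyltrifluoroborate, BF3·OEt2, CH2Cl2, −78 °C) then adds the allyl group anti to the C5–O bond under Felkin–Anh (polar) control, which is the same face required by the main route, and comes back at 6.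

3. Step 17. What may go wrong: slow oxidative addition with competing six-membered lactonisation through O-5, sequestering of O-6 as a transannular hemiketal with C9, or base-induced epimerisation of the free triol at C8/C10. The fallback carbonylates before deprotection and sets out from 19. Pd-catalysed methoxycarbonylation (Pd(OAc)2, dppf, CO, MeOH, Et3N, DMF, 60 °C) gives the methyl acrylate F3 (methyl ester in place of Br). The acid conditions of step 16 (AcOH/THF/H2O, 45 °C) then remove acetonide and TES and close the γ-lactone with loss of methanol, coming back at 21.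

**Further compounds**

F1 | step 15 | (Z)-tert-butyldimethylsilyl enol ether of aldehyde 16 (O-8 cis to the ring oxygen; 4R,5S,6R,10S,7Z) | C2C[C@@](C)(O[Si](CC)(CC)CC)[C@H]1OC(C)(C)O[C@@H]1/C=C(\Br)CO/C(=C\O[Si](C)(C)C(C)(C)C)[C@@H](C)C2
F2 | step 4 | (4S,5S)-5-acetyl-N-methoxy-N,2,2-trimethyl-1,3-dioxolane-4-carboxamide | CC(=O)[C@H]1OC(C)(C)O[C@@H]1C(=O)N(C)OC
F3 | step 17 | methyl 2-[(4R,5S,6R,7R,8S,10S)-8-(tert-butyldimethylsilyloxy)-5,6-(isopropylidenedioxy)-4,10-dimethyl-9-oxo-4-(triethylsilyloxy)cyclodecan-7-yl]prop-2-enoate (target numbering) | C=C(C(=O)OC)[C@H]1[C@H](O[Si](C)(C)C(C)(C)C)C(=O)[C@@H](C)CCC[C@@](C)(O[Si](CC)(CC)CC)[C@H]2OC(C)(C)O[C@H]12
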